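**Retrosynthetic overview**
1. The guanine is built last on the finished cyclophane. C8 comes from an aryl aldehyde, and the rest comes from 2,6-diamino-5-nitrosopyrimidin-4-one (Traube synthesis from guanidine and methyl cyanoacetate).
2. The aldehyde is installed ortho to the MOM-protected phenol by directed lithiation of the N,N'-protected piperazinomycin core.
3. Key disconnection: both CH2–N bonds of the piperazine are cut at once, which gives a diaryl-ether-tethered bis-(S)-2-benzylaziridine. In the forward direction, a head-to-tail double ring expansion (two 3-rings to one 6-ring) closes the piperazine and the 14-membered ring together.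
4. The bis-aziridine comes from a dibromo diaryl ether (Ullmann coupling, then para-bromination) and two equivalents of an (R)-aziridin-2-ylmethyl tosylate, which supplies both stereocentres.
5. Ring order: pyrimidinone (side branch), then piperazine plus macrocycle from the purchased aziridine rings, then the imidazole ring of the purine.

Assumption: the 7H-lactam tautomer in the target SMILES is one drawing of a mobile system, the product is isolated as the free base, and catechol mono-MOM ether and the N-(1-phenylethyl)aziridinemethanol are bought in the protected form shown.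

**Step 1**
Reactants: 1 2-(methoxymethoxy)phenol; 2 1-bromo-4-iodobenzene
Product: 3 1-(4-bromophenoxy)-2-(methoxymethoxy)benzene
Conditions: CuI (5 mol %), picolinic acid (10 mol %), K3PO4 (2 equiv), DMSO, 80 °C, 16 h
Reagents that add atoms: none
Why: This is a ligand-accelerated Ullmann diaryl ether synthesis in which copper reacts with C–I much faster than with C–Br at 80 °C, so the bromide is kept and the MOM acetal is inert to base.

**Step 2**
Reactants: 3 1-(4-bromophenoxy)-2-(methoxymethoxy)benzene
Product: 4 4-bromo-2-(4-bromophenoxy)-1-(methoxymethoxy)benzene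
Conditions: NBS (1.05 equiv), MeCN, 0 °C to rt
Reagents that add atoms: N-bromosuccinimide, O=C1CCC(=O)N1Br
Why: In this electrophilic aromatic bromination (SEAr) the OMOM oxygen is the strongest donor and directs to its free para position, while the aryloxy oxygen is a weaker donor and the bromophenoxy ring is deactivated.

**Step 3**
Reactants: 5 [(2R)-1-[(1R)-1-phenylethyl]aziridin-2-yl]methanol
Product: 6 [(2R)-1-[(1R)-1-phenylethyl]aziridin-2-yl]methyl 4-methylbenzenesulfonate
Conditions: TsCl (1.1 equiv), Et3N (1.5 equiv), DMAP (5 mol %), CH2Cl2, 0 °C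
Reagents that add atoms: p-toluenesulfonyl chloride, Cc1ccc(cc1)S(=O)(=O)Cl
Why: This is a plain O-sulfonylation of a primary alcohol, in which the tertiary aziridine nitrogen cannot be sulfonylated and the C2 stereocentre is not touched.

**Step 4**
Reactants: 4 4-bromo-2-(4-bromophenoxy)-1-(methoxymethoxy)benzene; 6 [(2R)-1-[(1R)-1-phenylethyl]aziridin-2-yl]methyl 4-methylbenzenesulfonate (2.2 equiv)
Product: 8 tethered bis-aziridine (2S)-2-[4-[2-(methoxymethoxy)-5-[[(2S)-1-[(1R)-1-phenylethyl]aziridin-2-yl]methyl]phenoxy]benzyl]-1-[(1R)-1-phenylethyl]aziridine, via bis-Grignard reagent 7 (not isolated)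
Conditions: Mg turnings, LiCl, THF, 25–40 °C; then Li2CuCl4 (5 mol %), 6, −20 °C to rt
Reagents that add atoms: none
Why: This is a Kochi-type copper-catalysed sp2–sp3 coupling of an aryl Grignard reagent with a primary tosylate, and because a non-activated N-alkylaziridine ring is not opened by organomagnesium or organocopper reagents, substitution occurs at the exocyclic CH2 and C2 keeps its geometry (the descriptor changes from R to S only because CH2Ar ranks below the ring CH2).

**Step 5**
Reactants: 8 tethered bis-aziridine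
Product: 9 N,N'-bis[(1R)-1-phenylethyl]-O-(methoxymethyl)piperazinomycin [(2S,5S)-piperazine bridged from C2 to C5 by CH2–(1,4-phenylene)–O–(aryl C3; OMOM at C4; CH2 at C1)–CH2; 14-membered ring]
Conditions: 2,6-lutidine·HI (0.3 equiv), NaI (0.5 equiv), MeCN, 82 °C, syringe-pump addition of 8 over 24 h (final 1 mM), then 12 h; aq NaHCO3
Reagents that add atoms: none
Why: Proposed new method: this is an intramolecular, macrocyclising head-to-tail [3+3] ring expansion of a tethered bis-aziridine, a stepwise ionic process in which catalytic H+/I− opens one aziridine at its unsubstituted CH2 to a β-iodoamine, the nitrogen of the second aziridine is alkylated by that CH2–I (closing the 14-membered ring), iodide reopens the resulting aziridinium at its CH2, and the freed secondary amine closes the piperazine 6-exo-tet and returns HI; only the two CH2–N bonds are broken and made, so both (S)-centres carry over unchanged, roughly 2 × 26 kcal/mol of aziridine strain pays for the cyclophane strain, and pseudo-high dilution suppresses oligomers; the closest known reaction type is the intermolecular halide/acid-catalysed dimerisation of N-alkylaziridines to 2,5-disubstituted piperazines, which has not been run within one molecule to bridge a ring.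

**Step 6**
Reactants: 9 N,N'-bis[(1R)-1-phenylethyl]-O-(methoxymethyl)piperazinomycin
Product: 11 the C5-carbaldehyde of 9 (CHO ortho to OMOM), via aryllithium 10 (not isolated)
Conditions: s-BuLi (1.3 equiv), TMEDA, THF, −78 °C, 1 h; DMF (3 equiv), −78 to 0 °C; aq NH4Cl
Reagents that add atoms: N,N-dimethylformamide, CN(C)C=O
Why: In this directed ortho-metalation followed by formylation, OMOM is the strongest directing group present, C5 is its only free ortho position, and the substrate has no acidic N–H or O–H.

**Step 7**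
Reactants: 12 guanidine hydrochloride; 13 methyl cyanoacetate
Product: 15 2,6-diamino-5-nitrosopyrimidin-4(3H)-one, via 2,6-diaminopyrimidin-4(3H)-one 14 (not isolated)
Conditions: NaOMe, MeOH, reflux, 4 h; remove MeOH, H2O, AcOH (pH 4–5), NaNO2 (1.05 equiv), 20–50 °C; filter
Reagents that add atoms: sodium nitrite, [Na+].[O-]N=O
Why: This is a Traube pyrimidine synthesis (guanidine/cyanoacetate cyclocondensation) followed in the same pot by electrophilic C-nitrosation of the very electron-rich C5.

**Step 8**
Reactants: 11 the C5-carbaldehyde of 9; 15 2,6-diamino-5-nitrosopyrimidin-4(3H)-one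
Product: 18 8-aryl guanine with MOM and both N-(1-phenylethyl) groups still in place, via triaminopyrimidinone 16 (not isolated), via Schiff base 17 (not isolated)
Conditions: 15, Na2S2O4 (2.2 equiv), DMSO–H2O 9:1, N2, 60 °C, 0.5 h; add 11, 80 °C, 2 h; then open to air, 110 °C, 10 h
Reagents that add atoms: none
Why: In this Traube-type purine annulation, dithionite reduces the nitroso group, the most nucleophilic 5-NH2 forms the Schiff base, the 6-NH2 adds to it, and the bisulfite-assisted aerobic dehydrogenation known from benzimidazole and 8-arylxanthine synthesis aromatises the imidazole ring, while the tertiary amines and the stereocentres are bystanders.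

**Step 9**
Reactants: 18 protected 8-aryl guanine
Product: 20 guanipiperazine A, via free phenol 19 (not isolated)
Conditions: 3 M HCl in MeOH, 50 °C, 2 h, evaporate; then H2 (4 bar), 20 % Pd(OH)2/C, MeOH–H2O, 50 °C; neutralise, reverse-phase chromatography
Reagents that add atoms: none
Why: Acid-catalysed acetal exchange removes MOM while both nitrogens are still tertiary, so the formaldehyde equivalent leaves as volatile dimethoxymethane and cannot N-methylate, and Pearlman hydrogenolysis then cleaves only the two benzylic N–CH(CH3)Ph bonds because the ring C–N bonds are homobenzylic, which leaves both (S)-centres untouched.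

**Compound list**
1 | 2-(methoxymethoxy)phenol | COCOc1ccccc1O | starting material
2 | 1-bromo-4-iodobenzene | Brc1ccc(I)cc1 | starting material
3 | 1-(4-bromophenoxy)-2-(methoxymethoxy)benzene | COCOc1ccccc1Oc1ccc(Br)cc1 | intermediate
4 | 4-bromo-2-(4-bromophenoxy)-1-(methoxymethoxy)benzene | COCOc1ccc(Br)cc1Oc1ccc(Br)cc1 | intermediate
5 | [(2R)-1-[(1R)-1-phenylethyl]aziridin-2-yl]methanol | OC[C@H]1CN1[C@H](C)c1ccccc1 | starting material
6 | [(2R)-1-[(1R)-1-phenylethyl]aziridin-2-yl]methyl 4-methylbenzenesulfonate | Cc1ccc(cc1)S(=O)(=O)OC[C@H]1CN1[C@H](C)c1ccccc1 | intermediate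
7 | bis-Grignard reagent of 4 (not isolated) | COCOc1ccc([Mg]Br)cc1Oc1ccc([Mg]Br)cc1 | intermediate
8 | diaryl-ether-tethered bis[(2S)-1-[(1R)-1-phenylethyl]aziridin-2-ylmethyl] compound | COCOc1ccc(C[C@H]2CN2[C@H](C)c2ccccc2)cc1Oc1ccc(C[C@H]2CN2[C@H](C)c2ccccc2)cc1 | intermediate
9 | N,N'-bis[(1R)-1-phenylethyl]-O-(methoxymethyl)piperazinomycin, (2S,5S) | COCOc1ccc2cc1Oc1ccc(cc1)C[C@H]3CN([C@H](C)c4ccccc4)[C@H](CN3[C@H](C)c4ccccc4)C2 | intermediate
10 | C5-lithio derivative of 9 (not isolated) | COCOc1c([Li])cc2cc1Oc1ccc(cc1)C[C@H]3CN([C@H](C)c4ccccc4)[C@H](CN3[C@H](C)c4ccccc4)C2 | intermediate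
11 | C5-carbaldehyde of 9 | COCOc1c(C=O)cc2cc1Oc1ccc(cc1)C[C@H]3CN([C@H](C)c4ccccc4)[C@H](CN3[C@H](C)c4ccccc4)C2 | intermediate
12 | guanidine hydrochloride | NC(N)=N.Cl | starting material
13 | methyl cyanoacetate | COC(=O)CC#N | starting material
14 | 2,6-diaminopyrimidin-4(3H)-one (not isolated) | Nc1cc(=O)[nH]c(N)n1 | intermediate
15 | 2,6-diamino-5-nitrosopyrimidin-4(3H)-one | Nc1nc(N)c(N=O)c(=O)[nH]1 | intermediate
16 | 2,5,6-triaminopyrimidin-4(3H)-one (not isolated) | Nc1nc(N)c(N)c(=O)[nH]1 | intermediate
17 | (E)-5-(arylmethylideneamino) Schiff base of 16 and 11 (not isolated) | Nc1nc(N)c(/N=C/c2cc3cc(c2OCOC)Oc2ccc(cc2)C[C@H]2CN([C@H](C)c4ccccc4)[C@H](CN2[C@H](C)c2ccccc2)C3)c(=O)[nH]1 | intermediate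
18 | O-MOM-N,N'-bis[(1R)-1-phenylethyl]guanipiperazine A | Nc1nc2nc(-c3cc4cc(c3OCOC)Oc3ccc(cc3)C[C@H]3CN([C@H](C)c5ccccc5)[C@H](CN3[C@H](C)c3ccccc3)C4)[nH]c2c(=O)[nH]1 | intermediate
19 | N,N'-bis[(1R)-1-phenylethyl]guanipiperazine A (free phenol, not isolated) | Nc1nc2nc(-c3cc4cc(c3O)Oc3ccc(cc3)C[C@H]3CN([C@H](C)c5ccccc5)[C@H](CN3[C@H](C)c3ccccc3)C4)[nH]c2c(=O)[nH]1 | intermediate
20 | guanipiperazine A | Nc1nc2nc(-c3cc4cc(c3O)Oc3ccc(cc3)C[C@H]3CN[C@H](CN3)C4)[nH]c2c(=O)[nH]1 | target

**Step count**
- Total steps: 9.
- Longest linear sequence: 7 (steps 1, 2, 4, 5, 6, 8, 9).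

**Steps most likely to fail**

**Step 5 (the new step).**
- Risks:
  - Oligomerisation may outrun closure of the strained 14-membered ring.
  - N-alkylation is slowed by the α-branched N-substituents.
  - Reversible opening to a secondary iodide could erode configuration. Any epimer would be a separable diastereomer because of the (R)-phenylethyl groups.
- Fallback (known chemistry): it sets out from 6 and comes back at 9, and it closes the macrocycle at the diaryl ether C–O bond on a preformed piperazine instead of at C–N. Commercial 1-bromo-2-(methoxymethoxy)benzene is iodinated para to OMOM (NIS, MeCN) to give 2-bromo-4-iodo-1-(methoxymethoxy)benzene F1. Selective I/Mg exchange (i-PrMgCl·LiCl, −20 °C) gives [3-bromo-4-(methoxymethoxy)phenyl]magnesium chloride F2, which is coupled with 6 (Li2CuCl4 cat.) to the bromo aziridine F3. Commercial (4-bromophenoxy)(tert-butyl)dimethylsilane gives with Mg the [4-(tert-butyldimethylsilyloxy)phenyl]magnesium bromide F4, and coupling with 6 gives the silyloxy aziridine F5. F3 and three equivalents of F5 are dimerised intermolecularly (2,6-lutidine·HI, NaI, MeCN, 0.5 M, 82 °C), and the mixed (2S,5S)-piperazine F6 is separated from the homodimers. TBAF frees the phenol F7, and intramolecular Ullmann etherification (CuI, N,N-dimethylglycine, Cs2CO3, dioxane, 110 °C, 2 mM) gives 9.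

**Step 4.**
- Risks:
  - The Grignard reagent may attack at sulfur of the tosylate.
  - Lewis-acid-assisted aziridine opening may compete.
  - Partial stereochemical leakage could occur through neighbouring-group participation of the aziridine nitrogen.
- Fallback: it sets out from 4 (through 7) and comes back at 8, and it builds the aziridines after the C–C bond instead of coupling them intact. Reagent 7 opens (R)-epichlorohydrin at the epoxide CH2 (CuI cat., THF, −30 °C) to give the bis-chlorohydrin F8. Heating with (R)-1-phenylethylamine and K2CO3 in EtOH proceeds through the terminal epoxides and gives the bis(amino alcohol) F9. Intramolecular Mitsunobu closure (PPh3, DIAD, THF) forms both aziridines with inversion at the carbinol carbons, (R) to (S), and gives 8.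

**Step 8.**
- Risks:
  - The pyrimidine is poorly soluble.
  - Triamine 16 is air-sensitive.
  - Aerobic dehydrogenation of a hindered ortho-alkoxy aryl imine may stall.
- Fallback: it sets out from 9 (lithiated to 10 as in step 6) and comes back at 18, and it uses acylation and dehydration instead of oxidative imine cyclisation. Aryllithium 10 is quenched with CO2 to give the carboxylic acid F10. EDC·HCl/HOBt coupling with 16 (made from 15 with Na2S2O4 and isolated as its sulfate) acylates the 5-NH2 to give the 5-carboxamide F11. Cyclodehydration in 2 M NaOH–dioxane at reflux then gives 18.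

**Further compounds**
F1 | step 5 | 2-bromo-4-iodo-1-(methoxymethoxy)benzene | COCOc1ccc(I)cc1Br
F2 | step 5 | [3-bromo-4-(methoxymethoxy)phenyl]magnesium chloride | COCOc1ccc([Mg]Cl)cc1Br
F3 | step 5 | (2S)-2-[3-bromo-4-(methoxymethoxy)benzyl]-1-[(1R)-1-phenylethyl]aziridine | COCOc1ccc(C[C@H]2CN2[C@H](C)c2ccccc2)cc1Br
F4 | step 5 | [4-(tert-butyldimethylsilyloxy)phenyl]magnesium bromide | CC(C)(C)[Si](C)(C)Oc1ccc([Mg]Br)cc1
F5 | step 5 | (2S)-2-[4-(tert-butyldimethylsilyloxy)benzyl]-1-[(1R)-1-phenylethyl]aziridine | CC(C)(C)[Si](C)(C)Oc1ccc(C[C@H]2CN2[C@H](C)c2ccccc2)cc1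
F6 | step 5 | (2S,5S)-2-[3-bromo-4-(methoxymethoxy)benzyl]-5-[4-(tert-butyldimethylsilyloxy)benzyl]-1,4-bis[(1R)-1-phenylethyl]piperazine | CC(C)(C)[Si](C)(C)Oc1ccc(cc1)C[C@H]1CN([C@H](C)c2ccccc2)[C@H](CN1[C@H](C)c1ccccc1)Cc1ccc(OCOC)c(Br)c1
F7 | step 5 | 4-[[(2S,5S)-5-[3-bromo-4-(methoxymethoxy)benzyl]-1,4-bis[(1R)-1-phenylethyl]piperazin-2-yl]methyl]phenol | Oc1ccc(cc1)C[C@H]1CN([C@H](C)c2ccccc2)[C@H](CN1[C@H](C)c1ccccc1)Cc1ccc(OCOC)c(Br)c1
F8 | step 4 | (2R)-1-chloro-3-[4-[5-[(2R)-3-chloro-2-hydroxypropyl]-2-(methoxymethoxy)phenoxy]phenyl]propan-2-ol | COCOc1ccc(C[C@@H](O)CCl)cc1Oc1ccc(C[C@@H](O)CCl)cc1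
F9 | step 4 | (2R)-1-[4-[5-[(2R)-2-hydroxy-3-[[(1R)-1-phenylethyl]amino]propyl]-2-(methoxymethoxy)phenoxy]phenyl]-3-[[(1R)-1-phenylethyl]amino]propan-2-ol | COCOc1ccc(C[C@@H](O)CN[C@H](C)c2ccccc2)cc1Oc1ccc(C[C@@H](O)CN[C@H](C)c2ccccc2)cc1
F10 | step 8 | C5-carboxylic acid of 9 | COCOc1c(C(=O)O)cc2cc1Oc1ccc(cc1)C[C@H]3CN([C@H](C)c4ccccc4)[C@H](CN3[C@H](C)c4ccccc4)C2
F11 | step 8 | N-(2,6-diamino-4-oxo-3,4-dihydropyrimidin-5-yl) amide of F10 | Nc1nc(N)c(NC(=O)c2cc3cc(c2OCOC)Oc2ccc(cc2)C[C@H]2CN([C@H](C)c4ccccc4)[C@H](CN2[C@H](C)c2ccccc2)C3)c(=O)[nH]1
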